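## Structural features

The target is a C27 apo-carotenoid built on a 2,4,5,6,7,7a-hexahydrobenzofuran. The cyclohexane ring C1–C6 (gem-dimethyl at C1, carbinol at C3, methyl at C5) is fused through C5–C6 to a 2,5-dihydrofuran ring O–C5–C6=C7–C8, and C8 carries a hexaene chain (C9 to C10') ending in a primary allylic alcohol. There are three stereocentres: C3 (S), the fully substituted ether carbon C5 (R), which is 1,3 to C3 in the six-membered ring, and the ether methine C8 (S), which faces C5 across the ring oxygen. The chain is Z at C9=C10 and E at the other five double bonds. The C8–O bond is doubly allylic and ionises with traces of acid, which would epimerise C8 or open the ring; the (9Z) bond, the polyene and the terminal allylic alcohol are sensitive to acid, light, oxygen and strong base. Because the C5–O bond must lie close to the plane of C6=C7, the C5 methyl should be pseudo-axial and syn to the axial methyl on C1, and the C3 hydroxyl of the target stands on that same face, so it is the hindered axial epimer. The real difficulty is twofold: C8 has no neighbour that could bias it, and the trans relation of the oxygens on C3 and C5 runs against the facial preference that the gem-dimethyl ring imposes on reagents. The key step exploits the array O–C5, C6=C7, C8–H next to the (Z)-C9=C10 alkene: this is what a C5,C6-diol with a (Z)-enynyl group on C6 becomes when the C5 hydroxyl adds to the distal alkyne carbon C8, the C6 hydroxyl leaves and a hydride is delivered to C8.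

## Logic of the disconnections

25 ⇒ 24. No skeletal bond is cut; the C10' alcohol and the C3 carbinol are both taken back to carbonyl groups. The C3 hydroxyl of 25 is the axial epimer: substitution with inversion would have to pass between the two axial methyl groups, whereas hydride addition to a C3 ketone from the open face should give exactly this epimer. The gain is that C3 need not be carried in its final configuration and that one reagent finishes both ends of the molecule. The forward step must be fully face-selective at C3 and must spare the acid-labile C8–O bond.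

24 ⇒ 17 + 22. The C11=C12 double bond is cut (Horner–Wadsworth–Emmons), dividing the molecule into the stereochemically dense bicycle and an achiral tetraene. The carbanion is placed on C12, because an anion at C11 would be delocalised to C9 and could expel the ring oxygen from C8. The forward step must give the E alkene under base mild enough to leave H8, the (9Z) bond and the β-alkoxy ketone of 17 alone, so 23 is formed first and used cold.

22 ⇒ 21 ⇒ 20 ⇒ 19 ⇒ 18. The C12–P bond (Arbuzov), the C12 oxidation level and the C12'=C11' double bond (olefination with triethyl phosphonoacetate) are taken back in turn. This reduces the whole C12–C10' piece to the symmetrical, commercial 18. The first olefination must stop at one end of 18, and the aldehyde of 19 must be reduced without touching the ester.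

17 ⇒ 16 ⇒ 15. Only oxidation levels and silyl groups change. Both hydroxyls of 16 are oxidised together, so the detour through the C3 ketone costs no step compared with oxidising the allylic alcohol alone. The forward steps must be non-acidic and at most weakly basic.

15 ⇒ 12 (key disconnection). The O–C8 and C8–H bonds are cut and the C6 hydroxyl and the C7≡C8 triple bond are restored, by way of 14 and 13. This removes the five-membered ring and the C8 stereocentre in one operation and leaves a monocyclic diol. Three demands follow:
- The alkynyl group on C6 must be cis to the C5 hydroxyl. Only that epimer can close a cis-fused ring.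
- The oxygen on C11 lies cis to the alkyne and must stay out of the reaction, hence a bulky, acid-stable silyl group.
- The face of hydride delivery at C8 must be dictated by the catalyst.

12 ⇒ 8 + 10 (through 11). The C6–C7 bond is cut, giving 8, which cannot enolise, and 11. For the alkyne to enter cis to the C5 oxygen, that oxygen must be equatorial in the reacting chair, with both flanking axial positions taken by methyl groups on the other face. This holds only when the silyloxy group on C3 is cis to the C5 oxygen. With the C3 configuration of 25 the C5 oxygen would be axial and the acetylide would be expected to enter anti to it. For this reason C3 is carried as its epimer from the start and corrected in the last step.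

8 ⇒ 5 ⇒ 3 ⇒ 2 ⇒ 1. The C5–O bond is cut (Rubottom oxidation of 5); 5 is traced to 3 (conjugate reduction, silylation of 4), the silyl ether to 2, and the carbinol to prochiral 1 (asymmetric transfer hydrogenation). The equatorial C3 silyloxy group that serves the alkynylation also places the pseudo-axial C1 methyl on the upper face of 5, so the peracid should add from the lower face and give the (5R) centre. All absolute stereochemistry of the ring then flows from one catalytic reduction; that step must be highly enantioselective and the reduction of 3 cleanly 1,4.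

10 ⇒ 9. Only the O–Si bond is cut. 9 is commercial and already holds the (Z) geometry of C9=C10, which no later step may isomerise.

## Other disconnections considered

Alternative 1: The cut goes through C5–O and C4–C5, so the oxygen ring comes first and the carbocycle later.
- Forward: Cu(acac)2 decomposes the diazoketone (5S)-5-(allyloxy)-2-diazo-7-(triisopropylsilyl)hept-6-yn-3-one A2. The copper carbenoid at C5 is trapped by the allyl ether oxygen on C8, and the oxonium ylide undergoes a [2,3]-shift that moves the allyl group to C5, giving the furanone A1.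
- In favour: this is an established reaction class. C8 is the enantiopure ether carbon of A2 and relays its configuration to the fully substituted C5 within a five-membered transition state, so no chiral catalyst is needed. On precedent and mechanistic certainty of the key step this alternative is the better of the two.
- Against: A1 holds only C4 to C8 of the bicycle. Still to be made are the cyclohexane (a quaternary C1 added to the hindered C6 ketone, ring closure onto the allyl terminus, an oxygen at C3 with regio- and facial control), the C6=C7 alkene and the (Z)-C9=C10 alkene from the silyl alkyne. With both a methyl and an allyl group on the ylide carbon, the C5/C8 diastereoselectivity is less assured than in simpler cases.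
- Comparison: the chosen plan takes the six-membered ring ready-made and forms the heterocycle last, which suits the structure better, and it is clearly shorter.

Alternative 2: The cut goes through C3–C4 and C5–O, opening both rings to the acyclic dienyl aldehyde A4.
- Forward: a confined imidodiphosphorimidate acid activates the C3 aldehyde, the terminal methylene C4 of the isopropenyl group attacks it (six-membered ring), and the tertiary allyl cation at C5 is captured by the silyl ether oxygen on C8 (five-membered ring). The triethylsilyl group ends on O3 and the product is A3.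
- In favour: no other plan creates as much in one step (two rings, one C–C and one C–O bond, C3 and C5 together), and it is convergent. In gain of complexity per step it is the better.
- Against: A4 needs a stereodefined trisubstituted diene and an enantiopure, doubly allylic silyl ether at C8 that a strong acid may ionise. The chair-like closure places O3 equatorial, which is the C3 epimer. Correcting it by substitution with inversion must bring the nucleophile in between the axial methyls on C1 and C5, the least favourable trajectory in the molecule.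
- Comparison: the oxidation and hydride reduction of the chosen plan would repair C3 here as well, so on that point the two are equal. The cascade is no better precedented on such a substrate than the relay of the chosen plan, and the step counts should be close.

Alternative 3: The cut removes both C–O bonds of the dihydrofuran and leads back to the ring diene A6.
- Forward: sensitised singlet oxygen adds across C5 and C8 of the s-cis diene to give the endoperoxide A7. PPh3 then attacks the less hindered peroxide oxygen (on C8), and the C5 alkoxide closes onto C8 with inversion and loss of the phosphorus-bound oxygen, giving A5.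
- In favour: A6 is a standard C15 building block, and the heterocycle is made in one pot with known reaction types. The C5/C8 relation is fixed by the mechanism: suprafacial addition followed by one inversion puts the C5 methyl trans to H8, as in the target. On step economy and precedent this alternative is the better of the two.
- Against: both centres depend on a single event, the face of the ring attacked by singlet oxygen. The face required (anti to the C3 silyloxy group) is the one carrying the pseudo-axial C1 methyl when that group is equatorial, so the intrinsic preference is expected to be weak or opposite, with no reagent handle to change it. The ene reaction at the tetrasubstituted C5=C6 bond competes.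
- Comparison: in the chosen plan C5 follows from a matched substrate preference and C8 is set separately by a catalyst. If the C3 tactic of the chosen plan (epimeric silyloxy group, then oxidation and hydride reduction) were grafted on, this alternative would be a serious rival.

Key step: step 7

Assumption: the sense of induction of the ruthenium catalyst is taken by analogy with the usual model, RuCl(p-cymene)[(R,R)-TsDPEN] for (4R)-2; if that sense is the reverse, the mirror-image catalyst is used in the same step. The phosphoric acid is defined as the enantiomer that gives (8S)-15.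

Remark on the design: the precursor 12 and the product 15 of the key step have the required skeletons, with three changes.
- C6 is one defined epimer (alkynyl cis to the C5 hydroxyl), since only it can close a cis-fused ring.
- C3 is carried as the (R) epimer, which steers steps 4 and 6, and is inverted through the ketone in steps 9 and 15.
- O11 carries a tert-butyldiphenylsilyl group.

In step 7, TRIP is 3,3'-bis(2,4,6-triisopropylphenyl)-1,1'-binaphthyl-2,2'-diyl hydrogen phosphate and the Hantzsch ester is diethyl 2,6-dimethyl-1,4-dihydropyridine-3,5-dicarboxylate.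

## Route

Step 1
Reactants: 1 ketoisophorone (2,6,6-trimethylcyclohex-2-ene-1,4-dione)
Product: 2 (4R)-4-hydroxy-2,6,6-trimethylcyclohex-2-en-1-one
Conditions: RuCl(p-cymene)[(R,R)-TsDPEN] (0.5 mol%), i-PrOH, rt
Reagents that add atoms: none
Why: Noyori-type asymmetric transfer hydrogenation of an unsaturated ketone; only the C4 carbonyl is accessible (C1 lies between the gem-dimethyl carbon and the methyl-bearing alkene carbon), and the alkene takes the place of the aryl group in the usual model, which should set C4 (R).

Step 2
Reactants: 2 (4R)-4-hydroxy-2,6,6-trimethylcyclohex-2-en-1-one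
Product: 3 (4R)-4-[(tert-butyldimethylsilyl)oxy]-2,6,6-trimethylcyclohex-2-en-1-one
Conditions: TBSCl, imidazole, DMF, rt
Reagents that add atoms: tert-butyl(chloro)dimethylsilane CC(C)(C)[Si](C)(C)Cl
Why: Standard silylation of a secondary allylic alcohol; the ether survives the hydride and organolithium steps and, once C5 is saturated, takes the equatorial position that fixes the ring conformation used in steps 4 and 6.

Step 3
Reactants: 3 (4R)-4-[(tert-butyldimethylsilyl)oxy]-2,6,6-trimethylcyclohex-2-en-1-one
Product: 5 tert-butyl(dimethyl){[(1S)-3,5,5-trimethyl-4-[(trimethylsilyl)oxy]cyclohex-3-en-1-yl]oxy}silane, via lithium enolate 4 (not isolated)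
Conditions: Li[HB(s-Bu)3], THF, −78 °C; then Me3SiCl, Et3N, −78 °C to rt
Reagents that add atoms: chlorotrimethylsilane C[Si](C)(C)Cl
Why: Conjugate reduction of a cyclohexenone whose carbonyl is shielded by the gem-dimethyl carbon, then O-silylation of the enolate; the enol ether can form on one side only and the carbinol centre is untouched.

Step 4
Reactants: 5 tert-butyl(dimethyl){[(1S)-3,5,5-trimethyl-4-[(trimethylsilyl)oxy]cyclohex-3-en-1-yl]oxy}silane
Product: 8 (2R,4R)-4-[(tert-butyldimethylsilyl)oxy]-2-hydroxy-2,6,6-trimethylcyclohexan-1-one, via silyloxy epoxide 6 (not isolated), via silyloxy ketone 7 (not isolated)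
Conditions: mCPBA, NaHCO3, CH2Cl2, −20 to 0 °C; then citric acid, MeOH, rt
Reagents that add atoms: 3-chloroperoxybenzoic acid OOC(=O)c1cccc(Cl)c1
Why: Rubottom oxidation; with the C3 silyloxy group equatorial the pseudo-axial C1 methyl covers the upper face of the enol ether, so the peracid should add from the lower face, syn to the silyloxy group, and set C5 (R). Epoxide 6 opens with a 1,4-silyl shift to 7, and the trimethylsilyl group is removed by mild acid that leaves the secondary silyl ether alone.

Step 5
Reactants: 9 (2Z)-3-methylpent-2-en-4-yn-1-ol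
Product: 10 tert-butyl{[(2Z)-3-methylpent-2-en-4-yn-1-yl]oxy}diphenylsilane
Conditions: TBDPSCl, imidazole, CH2Cl2, 0 °C to rt
Reagents that add atoms: tert-butyl(chloro)diphenylsilane CC(C)(C)[Si](Cl)(c1ccccc1)c1ccccc1
Why: Silylation of the primary allylic alcohol; the diphenyl-tert-butylsilyl group is chosen because in step 7 this oxygen sits cis to the gold-activated alkyne and must neither add to it nor be cleaved by the phosphoric acid.

Step 6
Reactants: 10 tert-butyl{[(2Z)-3-methylpent-2-en-4-yn-1-yl]oxy}diphenylsilane; 8 (2R,4R)-4-[(tert-butyldimethylsilyl)oxy]-2-hydroxy-2,6,6-trimethylcyclohexan-1-one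
Product: 12 (1S,2R,4R)-4-[(tert-butyldimethylsilyl)oxy]-1-{(3Z)-5-[(tert-butyldiphenylsilyl)oxy]-3-methylpent-3-en-1-yn-1-yl}-2,6,6-trimethylcyclohexane-1,2-diol, via lithium acetylide 11 (not isolated)
Conditions: 10 (2.5 equiv), n-BuLi (2.4 equiv), THF, −78 °C; then 8, −78 to 0 °C; aq. NH4Cl
Reagents that add atoms: none
Why: 1,2-Addition of a lithium acetylide to a ketone that cannot enolise, the first equivalent deprotonating the hydroxyl. In the chair with the C3 silyloxy group and the lithium-bound C5 oxygen equatorial, the C1 and C5 methyls are both axial on one face, so the slim nucleophile should enter axially from the other face. The alkynyl group then ends cis to the C5 hydroxyl (C6 S), the only arrangement from which the cis-fused ring of step 7 can close.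

Step 7
Reactants: 12 (1S,2R,4R)-4-[(tert-butyldimethylsilyl)oxy]-1-{(3Z)-5-[(tert-butyldiphenylsilyl)oxy]-3-methylpent-3-en-1-yn-1-yl}-2,6,6-trimethylcyclohexane-1,2-diol
Product: 15 (2S,6R,7aR)-6-[(tert-butyldimethylsilyl)oxy]-2-{(2Z)-4-[(tert-butyldiphenylsilyl)oxy]but-2-en-2-yl}-4,4,7a-trimethyl-2,4,5,6,7,7a-hexahydro-1-benzofuran, via dihydrofuranol 13 (not isolated), via furanium phosphate 14 (not isolated)
Conditions: (Ph3P)AuMe (5 mol%), TRIP (10 mol%, enantiomer chosen for the C8 configuration of 15), Hantzsch ester (1.3 equiv), 5 Å molecular sieves, toluene, 0 °C to rt; Et3N quench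
Reagents that add atoms: none
Why: Proposed new method: the phosphate complex of monovalent gold formed from (Ph3P)AuMe and the acid binds the C7≡C8 alkyne, and the equatorial C5 hydroxyl, gauche to the axial alkynyl group, adds to C8 in a 5-endo-dig closure; protodeauration gives the cis-fused dihydrofuranol 13. The remaining free acid ionises the tertiary C6 hydroxyl, which is allylic to the new enol ether, to the 2H-furanium ion 14, held as a contact ion pair with the chiral phosphate, and the Hantzsch ester transfers hydride to C8, leaving the alkene at C6=C7. The closest known reaction types are the gold-catalysed 5-endo-dig cyclisation of 3-alkyne-1,2-diols, which normally ends in furans, and relays in which a cation made by metal-catalysed alkyne cyclisation is reduced by a Hantzsch ester under chiral phosphate control; new here is their union on a diol whose C5 is fully substituted, so that aromatisation is blocked and the cation has to be reduced. The one new stereocentre, C8, is set by the chiral anion (reagent control), the substrate's own bias being small because C8 lies across the ring oxygen from C5. The step needs hydride at C8 only: C6 is shielded by its two fully substituted neighbours C1 and C5, C10 should carry little charge because the (Z)-trisubstituted alkene is twisted out of the furanium plane by allylic strain, and C8 is the oxocarbenium carbon. Ring closure is expected to outrun Meyer–Schuster and pinacol pathways because the hydroxyl is held next to the activated alkyne, and the methylgold precursor introduces no achiral counter-anion that could open a racemic path.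

Step 8
Reactants: 15 (2S,6R,7aR)-6-[(tert-butyldimethylsilyl)oxy]-2-{(2Z)-4-[(tert-butyldiphenylsilyl)oxy]but-2-en-2-yl}-4,4,7a-trimethyl-2,4,5,6,7,7a-hexahydro-1-benzofuran
Product: 16 (2S,6R,7aR)-2-[(2Z)-4-hydroxybut-2-en-2-yl]-4,4,7a-trimethyl-2,4,5,6,7,7a-hexahydro-1-benzofuran-6-ol
Conditions: Bu4NF, THF, 0 °C to rt
Reagents that add atoms: none
Why: Fluoride cleaves both silyl ethers; the doubly allylic ether at C8 is left alone by this non-acidic reagent.

Step 9
Reactants: 16 (2S,6R,7aR)-2-[(2Z)-4-hydroxybut-2-en-2-yl]-4,4,7a-trimethyl-2,4,5,6,7,7a-hexahydro-1-benzofuran-6-ol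
Product: 17 (2Z)-3-[(2S,7aR)-4,4,7a-trimethyl-6-oxo-2,4,5,6,7,7a-hexahydro-1-benzofuran-2-yl]but-2-enal
Conditions: Dess–Martin periodinane (3 equiv), NaHCO3, CH2Cl2, 0 °C to rt
Reagents that add atoms: none
Why: Dess–Martin oxidation of both alcohols under buffered, non-basic conditions should give the (Z)-enal without isomerisation and the C3 ketone. The C3 carbinol has served as control element and is removed here so that it can be re-made with the other configuration in step 15.

Step 10
Reactants: 18 (2E,4E,6E)-2,7-dimethylocta-2,4,6-trienedial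
Product: 19 ethyl (2E,4E,6E,8E)-4,9-dimethyl-10-oxodeca-2,4,6,8-tetraenoate
Conditions: (EtO)2P(O)CH2CO2Et (1.0 equiv), NaH, THF, 0 °C, slow addition to 18 (1.3 equiv)
Reagents that add atoms: triethyl phosphonoacetate CCOC(=O)CP(=O)(OCC)OCC
Why: Horner–Wadsworth–Emmons olefination with a stabilised phosphonate gives the (E)-enoate; one equivalent of anion added to an excess of the dialdehyde should stop at the first olefination, and unchanged 18 is recovered.

Step 11
Reactants: 19 ethyl (2E,4E,6E,8E)-4,9-dimethyl-10-oxodeca-2,4,6,8-tetraenoate
Product: 20 ethyl (2E,4E,6E,8E)-10-hydroxy-4,9-dimethyldeca-2,4,6,8-tetraenoate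
Conditions: NaBH4, EtOH, −20 °C
Reagents that add atoms: none
Why: Borohydride reduces the aldehyde 1,2 and leaves the conjugated ester untouched at low temperature.

Step 12
Reactants: 20 ethyl (2E,4E,6E,8E)-10-hydroxy-4,9-dimethyldeca-2,4,6,8-tetraenoate
Product: 21 ethyl (2E,4E,6E,8E)-10-bromo-4,9-dimethyldeca-2,4,6,8-tetraenoate
Conditions: PBr3, Et2O, −10 °C, dark
Reagents that add atoms: phosphorus tribromide BrP(Br)Br
Why: Conversion of a primary allylic alcohol into the bromide; the product is sensitive to light and heat and is used at once.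

Step 13
Reactants: 21 ethyl (2E,4E,6E,8E)-10-bromo-4,9-dimethyldeca-2,4,6,8-tetraenoate
Product: 22 ethyl (2E,4E,6E,8E)-10-(diethoxyphosphoryl)-4,9-dimethyldeca-2,4,6,8-tetraenoate
Conditions: P(OEt)3, toluene, 90 °C
Reagents that add atoms: triethyl phosphite CCOP(OCC)OCC
Why: Michaelis–Arbuzov reaction at the primary allylic carbon gives the phosphonate.

Step 14
Reactants: 17 (2Z)-3-[(2S,7aR)-4,4,7a-trimethyl-6-oxo-2,4,5,6,7,7a-hexahydro-1-benzofuran-2-yl]but-2-enal; 22 ethyl (2E,4E,6E,8E)-10-(diethoxyphosphoryl)-4,9-dimethyldeca-2,4,6,8-tetraenoate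
Product: 24 ethyl (2E,4E,6E,8E,10E,12Z)-4,9-dimethyl-13-[(2S,7aR)-4,4,7a-trimethyl-6-oxo-2,4,5,6,7,7a-hexahydro-1-benzofuran-2-yl]tetradeca-2,4,6,8,10,12-hexaenoate, via phosphonate anion 23 (not isolated)
Conditions: 22 (1.1 equiv), NaN(SiMe3)2 (1.05 equiv), THF, −78 °C; then 17, −78 to −30 °C
Reagents that add atoms: none
Why: Horner–Wadsworth–Emmons reaction of the delocalised phosphonate carbanion with the aldehyde, which is far more reactive than the ketone, should give the (11E) alkene. The anion is formed first with a slight deficit of base and kept cold, so that neither H8 nor the hydrogens next to the ketone are removed and the (9Z) bond is kept.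

Step 15
Reactants: 24 ethyl (2E,4E,6E,8E,10E,12Z)-4,9-dimethyl-13-[(2S,7aR)-4,4,7a-trimethyl-6-oxo-2,4,5,6,7,7a-hexahydro-1-benzofuran-2-yl]tetradeca-2,4,6,8,10,12-hexaenoate
Product: 25 (2E,4E,6E,8E,10E,12Z)-13-[(2S,6S,7aR)-6-hydroxy-4,4,7a-trimethyl-2,4,5,6,7,7a-hexahydro-1-benzofuran-2-yl]-4,9-dimethyltetradeca-2,4,6,8,10,12-hexaen-1-ol
Conditions: i-Bu2AlH (6 equiv), CH2Cl2, −78 to −40 °C; aq. potassium sodium tartrate
Reagents that add atoms: none
Why: The aluminium hydride reduces the ester to the primary allylic alcohol and the ketone to the carbinol. Hydride can reach C3 only from the face opposite the two 1,3-related axial methyls on C1 and C5, as in the reduction of 11-oxo steroids, so the hydroxyl should come out axial and cis to the C5 methyl, which is (3S).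

## Compound list

1 | ketoisophorone (2,6,6-trimethylcyclohex-2-ene-1,4-dione) | CC1=CC(=O)CC(C)(C)C1=O | starting material
2 | (4R)-4-hydroxy-2,6,6-trimethylcyclohex-2-en-1-one | CC1=C[C@H](O)CC(C)(C)C1=O | intermediate
3 | (4R)-4-[(tert-butyldimethylsilyl)oxy]-2,6,6-trimethylcyclohex-2-en-1-one | CC1=C[C@H](O[Si](C)(C)C(C)(C)C)CC(C)(C)C1=O | intermediate
4 | lithium (4S)-4-[(tert-butyldimethylsilyl)oxy]-2,6,6-trimethylcyclohex-1-en-1-olate | CC1=C([O-])C(C)(C)C[C@@H](O[Si](C)(C)C(C)(C)C)C1.[Li+] | intermediate
5 | tert-butyl(dimethyl){[(1S)-3,5,5-trimethyl-4-[(trimethylsilyl)oxy]cyclohex-3-en-1-yl]oxy}silane | CC1=C(O[Si](C)(C)C)C(C)(C)C[C@@H](O[Si](C)(C)C(C)(C)C)C1 | intermediate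
6 | (1R,4R,6R)-4-[(tert-butyldimethylsilyl)oxy]-2,2,6-trimethyl-1-[(trimethylsilyl)oxy]-7-oxabicyclo[4.1.0]heptane (epoxide oxygen cis to the C4 silyloxy group) | C[C@@]12C[C@H](O[Si](C)(C)C(C)(C)C)CC(C)(C)[C@]1(O[Si](C)(C)C)O2 | intermediate
7 | (2R,4R)-4-[(tert-butyldimethylsilyl)oxy]-2,6,6-trimethyl-2-[(trimethylsilyl)oxy]cyclohexan-1-one | C[C@@]1(O[Si](C)(C)C)C[C@H](O[Si](C)(C)C(C)(C)C)CC(C)(C)C1=O | intermediate
8 | (2R,4R)-4-[(tert-butyldimethylsilyl)oxy]-2-hydroxy-2,6,6-trimethylcyclohexan-1-one | C[C@@]1(O)C[C@H](O[Si](C)(C)C(C)(C)C)CC(C)(C)C1=O | intermediate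
9 | (2Z)-3-methylpent-2-en-4-yn-1-ol | C/C(C#C)=C/CO | starting material
10 | tert-butyl{[(2Z)-3-methylpent-2-en-4-yn-1-yl]oxy}diphenylsilane | C/C(C#C)=C/CO[Si](c1ccccc1)(c1ccccc1)C(C)(C)C | intermediate
11 | lithium (3Z)-5-[(tert-butyldiphenylsilyl)oxy]-3-methylpent-3-en-1-yn-1-ide | C/C(C#C[Li])=C/CO[Si](c1ccccc1)(c1ccccc1)C(C)(C)C | intermediate
12 | (1S,2R,4R)-4-[(tert-butyldimethylsilyl)oxy]-1-{(3Z)-5-[(tert-butyldiphenylsilyl)oxy]-3-methylpent-3-en-1-yn-1-yl}-2,6,6-trimethylcyclohexane-1,2-diol | C/C(=C/CO[Si](c1ccccc1)(c1ccccc1)C(C)(C)C)C#C[C@@]1(O)C(C)(C)C[C@@H](O[Si](C)(C)C(C)(C)C)C[C@@]1(C)O | intermediate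
13 | (3aR,6R,7aR)-6-[(tert-butyldimethylsilyl)oxy]-2-{(2Z)-4-[(tert-butyldiphenylsilyl)oxy]but-2-en-2-yl}-4,4,7a-trimethyl-3a,4,5,6,7,7a-hexahydro-1-benzofuran-3a-ol | C/C(=C/CO[Si](c1ccccc1)(c1ccccc1)C(C)(C)C)C1=C[C@@]2(O)C(C)(C)C[C@@H](O[Si](C)(C)C(C)(C)C)C[C@@]2(C)O1 | intermediate
14 | (6R,7aR)-6-[(tert-butyldimethylsilyl)oxy]-2-{(2Z)-4-[(tert-butyldiphenylsilyl)oxy]but-2-en-2-yl}-4,4,7a-trimethyl-5,6,7,7a-tetrahydro-4H-1-benzofuran-1-ium, ion pair with the TRIP phosphate (cation shown) | C/C(=C/CO[Si](c1ccccc1)(c1ccccc1)C(C)(C)C)C1=[O+][C@]2(C)C[C@H](O[Si](C)(C)C(C)(C)C)CC(C)(C)C2=C1 | intermediate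
15 | (2S,6R,7aR)-6-[(tert-butyldimethylsilyl)oxy]-2-{(2Z)-4-[(tert-butyldiphenylsilyl)oxy]but-2-en-2-yl}-4,4,7a-trimethyl-2,4,5,6,7,7a-hexahydro-1-benzofuran | C/C(=C/CO[Si](c1ccccc1)(c1ccccc1)C(C)(C)C)[C@@H]1C=C2C(C)(C)C[C@@H](O[Si](C)(C)C(C)(C)C)C[C@@]2(C)O1 | intermediate
16 | (2S,6R,7aR)-2-[(2Z)-4-hydroxybut-2-en-2-yl]-4,4,7a-trimethyl-2,4,5,6,7,7a-hexahydro-1-benzofuran-6-ol | C/C(=C/CO)[C@@H]1C=C2C(C)(C)C[C@@H](O)C[C@@]2(C)O1 | intermediate
17 | (2Z)-3-[(2S,7aR)-4,4,7a-trimethyl-6-oxo-2,4,5,6,7,7a-hexahydro-1-benzofuran-2-yl]but-2-enal | C/C(=C/C=O)[C@@H]1C=C2C(C)(C)CC(=O)C[C@@]2(C)O1 | intermediate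
18 | (2E,4E,6E)-2,7-dimethylocta-2,4,6-trienedial | O=C/C(C)=C/C=C/C=C(C)/C=O | starting material
19 | ethyl (2E,4E,6E,8E)-4,9-dimethyl-10-oxodeca-2,4,6,8-tetraenoate | CCOC(=O)/C=C/C(C)=C/C=C/C=C(C)/C=O | intermediate
20 | ethyl (2E,4E,6E,8E)-10-hydroxy-4,9-dimethyldeca-2,4,6,8-tetraenoate | CCOC(=O)/C=C/C(C)=C/C=C/C=C(C)/CO | intermediate
21 | ethyl (2E,4E,6E,8E)-10-bromo-4,9-dimethyldeca-2,4,6,8-tetraenoate | CCOC(=O)/C=C/C(C)=C/C=C/C=C(C)/CBr | intermediate
22 | ethyl (2E,4E,6E,8E)-10-(diethoxyphosphoryl)-4,9-dimethyldeca-2,4,6,8-tetraenoate | CCOC(=O)/C=C/C(C)=C/C=C/C=C(C)/CP(=O)(OCC)OCC | intermediate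
23 | sodium (2E,4E,6E,8E)-1-(diethoxyphosphoryl)-10-ethoxy-2,7-dimethyl-10-oxodeca-2,4,6,8-tetraen-1-ide | CCOC(=O)/C=C/C(C)=C/C=C/C=C(C)/[CH-]P(=O)(OCC)OCC.[Na+] | intermediate
24 | ethyl (2E,4E,6E,8E,10E,12Z)-4,9-dimethyl-13-[(2S,7aR)-4,4,7a-trimethyl-6-oxo-2,4,5,6,7,7a-hexahydro-1-benzofuran-2-yl]tetradeca-2,4,6,8,10,12-hexaenoate | C/C(=C/C=C/C(C)=C/C=C/C=C(C)/C=C/C(=O)OCC)[C@@H]1C=C2C(C)(C)CC(=O)C[C@@]2(C)O1 | intermediate
25 | (2E,4E,6E,8E,10E,12Z)-13-[(2S,6S,7aR)-6-hydroxy-4,4,7a-trimethyl-2,4,5,6,7,7a-hexahydro-1-benzofuran-2-yl]-4,9-dimethyltetradeca-2,4,6,8,10,12-hexaen-1-ol | C/C(=C/C=C/C(C)=C/C=C/C=C(C)/C=C/CO)[C@@H]1C=C2C(C)(C)C[C@H](O)C[C@@]2(C)O1 | target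

## Step count and least certain steps

Total: 15 steps. Longest linear sequence: 10 steps (1, 2, 3, 4, 6, 7, 8, 9, 14, 15); steps 5 and 10–13 are side branches.

Step 7 (key step, proposed new method). Three things may go wrong.
- Cyclisation by the gold phosphate may be slow, so that acid-driven Meyer–Schuster or pinacol-type rearrangement of the propargylic diol competes.
- Facial discrimination in the hydride transfer may be insufficient, or C8 may lose its configuration by re-ionisation of the doubly allylic ether.
- Hydride may be delivered to C10, or the enol ether may be protonated at C7 and over-reduced.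

The more electrophilic (Ph3P)AuNTf2 would speed the first stage but brings an achiral anion. The fallback uses known chemistry and gives up catalyst control. It sets out from 12: cyclisation with AgOTf in CH2Cl2 (the known 5-endo-dig closure of alkynediols) to 13, then, without isolation, Et3SiH and BF3·OEt2 at −78 °C (ionic hydrogenation of the furanium ion by a silane). This should give 15 together with the C8 epimer of 15 F1, which is a diastereomer and is removed by chromatography; the route is rejoined at 15.

Step 4. Facial selectivity at C5 may be eroded if the minor half-chair with an axial silyloxy group reacts, since it exposes the opposite face. The fallback adds reagent control. It sets out from 3: hydrogenation (H2, Pd/C, EtOAc) gives the saturated ketone (4S)-4-[(tert-butyldimethylsilyl)oxy]-2,2,6-trimethylcyclohexan-1-one F2 as both C6 epimers, which is irrelevant. Its potassium enolate (KN(SiMe3)2, THF, −78 °C) is hydroxylated with the enantiomer of (camphorsulfonyl)oxaziridine that is matched to the lower face. The route is rejoined at 8.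

Step 6. Addition to a ketone flanked by two fully substituted carbons may be slow, and on warming the α-alkoxide may undergo α-ketol rearrangement. The fallback forms the C8–C9 bond by cross-coupling instead. It sets out from 8: HC≡CMgBr with CeCl3 in THF adds the smallest possible alkyne, with the same facial preference, to give the ethynyl diol F3. Separately, commercial but-2-yn-1-ol is converted with NaAlH2(OCH2CH2OMe)2 and then I2 into (2Z)-3-iodobut-2-en-1-ol F4, which is silylated (TBDPSCl, imidazole) to the iodide F5. Sonogashira coupling of F3 with F5 (Pd(PPh3)4, CuI, i-Pr2NH) rejoins the route at 12.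

Step 14. Base may erode stereochemical integrity by removing H8 of the (Z)-enal, by Z to E isomerisation, or by retro-oxa-Michael opening at C5 through the enolate of the C3 ketone. The fallback changes the order of events so that the ketone never meets the carbanion. It sets out from 16: MnO2 in CH2Cl2 oxidises only the allylic alcohol to the hydroxy enal F6; olefination with 23 gives the hydroxy ester F7; Dess–Martin oxidation buffered with pyridine then rejoins the route at 24.

Step 15. Facial selectivity at C3 may be incomplete with the aluminium hydride, and the C3 epimers of the final polyene diol would be hard to separate. The fallback stages the two reductions. It sets out from 24: NaBH4 with CeCl3·7H2O in MeOH/THF at −40 °C (Luche reduction) reduces only the ketone, from the open face, to the (3S)-hydroxy ester F8, which can be freed of any C3 epimer at this more robust stage. i-Bu2AlH then reduces the ester and rejoins the route at 25.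

## Further compounds

F1 | step 7 | (2R,6R,7aR)-6-[(tert-butyldimethylsilyl)oxy]-2-{(2Z)-4-[(tert-butyldiphenylsilyl)oxy]but-2-en-2-yl}-4,4,7a-trimethyl-2,4,5,6,7,7a-hexahydro-1-benzofuran (C8 epimer of 15) | C/C(=C/CO[Si](c1ccccc1)(c1ccccc1)C(C)(C)C)[C@H]1C=C2C(C)(C)C[C@@H](O[Si](C)(C)C(C)(C)C)C[C@@]2(C)O1
F2 | step 4 | (4S)-4-[(tert-butyldimethylsilyl)oxy]-2,2,6-trimethylcyclohexan-1-one (both C6 epimers) | CC1C[C@H](O[Si](C)(C)C(C)(C)C)CC(C)(C)C1=O
F3 | step 6 | (1S,2R,4R)-4-[(tert-butyldimethylsilyl)oxy]-1-ethynyl-2,6,6-trimethylcyclohexane-1,2-diol | C#C[C@@]1(O)C(C)(C)C[C@@H](O[Si](C)(C)C(C)(C)C)C[C@@]1(C)O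
F4 | step 6 | (2Z)-3-iodobut-2-en-1-ol | C/C(I)=C/CO
F5 | step 6 | tert-butyl{[(2Z)-3-iodobut-2-en-1-yl]oxy}diphenylsilane | C/C(I)=C/CO[Si](c1ccccc1)(c1ccccc1)C(C)(C)C
F6 | step 14 | (2Z)-3-[(2S,6R,7aR)-6-hydroxy-4,4,7a-trimethyl-2,4,5,6,7,7a-hexahydro-1-benzofuran-2-yl]but-2-enal | C/C(=C/C=O)[C@@H]1C=C2C(C)(C)C[C@@H](O)C[C@@]2(C)O1
F7 | step 14 | ethyl (2E,4E,6E,8E,10E,12Z)-13-[(2S,6R,7aR)-6-hydroxy-4,4,7a-trimethyl-2,4,5,6,7,7a-hexahydro-1-benzofuran-2-yl]-4,9-dimethyltetradeca-2,4,6,8,10,12-hexaenoate | C/C(=C/C=C/C(C)=C/C=C/C=C(C)/C=C/C(=O)OCC)[C@@H]1C=C2C(C)(C)C[C@@H](O)C[C@@]2(C)O1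
F8 | step 15 | ethyl (2E,4E,6E,8E,10E,12Z)-13-[(2S,6S,7aR)-6-hydroxy-4,4,7a-trimethyl-2,4,5,6,7,7a-hexahydro-1-benzofuran-2-yl]-4,9-dimethyltetradeca-2,4,6,8,10,12-hexaenoate | C/C(=C/C=C/C(C)=C/C=C/C=C(C)/C=C/C(=O)OCC)[C@@H]1C=C2C(C)(C)C[C@H](O)C[C@@]2(C)O1
A1 | alternative 1 | (2R,5S)-2-allyl-2-methyl-5-[(triisopropylsilyl)ethynyl]dihydrofuran-3(2H)-one | CC(C)[Si](C(C)C)(C(C)C)C#C[C@@H]1CC(=O)[C@@](C)(CC=C)O1
A2 | alternative 1 | (5S)-5-(allyloxy)-2-diazo-7-(triisopropylsilyl)hept-6-yn-3-one | CC(C)[Si](C(C)C)(C(C)C)C#C[C@@H](OCC=C)CC(=O)C(C)=[N+]=[N-]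
A3 | alternative 2 | (2S,6R,7aR)-2-{(2Z)-4-[(tert-butyldiphenylsilyl)oxy]but-2-en-2-yl}-4,4,7a-trimethyl-6-[(triethylsilyl)oxy]-2,4,5,6,7,7a-hexahydro-1-benzofuran | C/C(=C/CO[Si](c1ccccc1)(c1ccccc1)C(C)(C)C)[C@@H]1C=C2C(C)(C)C[C@@H](O[Si](CC)(CC)CC)C[C@@]2(C)O1
A4 | alternative 2 | (4E,6S,7Z)-9-[(tert-butyldiphenylsilyl)oxy]-3,3,7-trimethyl-4-(prop-1-en-2-yl)-6-[(triethylsilyl)oxy]nona-4,7-dienal | C/C(=C/CO[Si](c1ccccc1)(c1ccccc1)C(C)(C)C)[C@@H](O[Si](CC)(CC)CC)/C=C(\C(C)=C)C(C)(C)CC=O
A5 | alternative 3 | ethyl (2Z)-3-[(2S,6S,7aR)-6-[(tert-butyldimethylsilyl)oxy]-4,4,7a-trimethyl-2,4,5,6,7,7a-hexahydro-1-benzofuran-2-yl]but-2-enoate | C/C(=C/C(=O)OCC)[C@@H]1C=C2C(C)(C)C[C@H](O[Si](C)(C)C(C)(C)C)C[C@@]2(C)O1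
A6 | alternative 3 | ethyl (2Z,4E)-5-[(4R)-4-[(tert-butyldimethylsilyl)oxy]-2,6,6-trimethylcyclohex-1-en-1-yl]-3-methylpenta-2,4-dienoate | C/C(=C/C(=O)OCC)/C=C/C1=C(C)C[C@@H](O[Si](C)(C)C(C)(C)C)CC1(C)C
A7 | alternative 3 | ethyl (2Z)-3-[5,8-epidioxy bicycle]but-2-enoate: the 5,8-endoperoxide of A6, peroxide bridge anti to the C3 silyloxy group, C5 methyl cis to H8 | C/C(=C/C(=O)OCC)[C@H]1C=C2C(C)(C)C[C@H](O[Si](C)(C)C(C)(C)C)C[C@@]2(C)OO1
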